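The plan disconnects the butenolide (ring C6–O–C12–C11=C7) at the bond between the lactone carbonyl C12 and the α-carbon C11 (germacrane numbering). The unit C7=C11(C13H2OH)–C12 is read as an exocyclic allene C7=C11=C13H2 flanked by the C6 hydroxyl, plus carbon monoxide. In one operation a PdCl2/CuCl2 chlorocyclocarbonylation of this macrocyclic 2,3-allenol turns O6–H and CO into an alkoxycarbonylpalladium group that adds to C11, closing the lactone, creating the tetrasubstituted C7=C11 alkene and leaving chloride on C13 for later exchange to hydroxyl. The allenol arises from a chromium-mediated closure of the ten-membered ring from a propargylic bromide and an enal derived from geranyl acetate.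

Key step: step 12

Remark (assumption): ring carbons carry germacrane numbers (C1–C15) throughout; C6 keeps one spatial arrangement from 17 onward although its CIP descriptor is R in 17 and 18 and S once C5 is an epoxide carbon; the (R,R)-ligand in step 5 is assigned from the usual facial model of that catalyst and its sense should be confirmed on the first batch.

Step 1
Reactants: 1 geranyl acetate
Product: 3 (2E,6E)-3,7-dimethyl-8-oxoocta-2,6-dien-1-yl acetate, via allylic alcohol 2 (not isolated)
Conditions: SeO2 (10 mol%), salicylic acid (10 mol%), t-BuOOH (3 equiv), CH2Cl2, rt; crude, then MnO2, CH2Cl2, rt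
Reagents that add atoms: tert-butyl hydroperoxide, CC(C)(C)OO
Why: Riley allylic oxidation attacks the E-methyl of the terminal trisubstituted alkene because the 2,3-alkene is deactivated by the allylic acetate, and MnO2 then takes the allylic alcohol to the E-enal without touching the ester.

Step 2
Reactants: 3 (2E,6E)-3,7-dimethyl-8-oxoocta-2,6-dien-1-yl acetate
Product: 4 (2E,6E)-3,7-dimethylnona-2,6,8-trien-1-yl acetate
Conditions: Ph3PCH3Br (1.1 equiv), KHMDS (1.05 equiv), THF, −78 to 0 °C
Reagents that add atoms: methyltriphenylphosphonium bromide, C[P+](c1ccccc1)(c1ccccc1)c1ccccc1.[Br-]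
Why: Wittig methylenation of the enal by the non-stabilised ylide is much faster than attack on the acetate at low temperature and leaves both trisubstituted alkenes unchanged.

Step 3
Reactants: 4 (2E,6E)-3,7-dimethylnona-2,6,8-trien-1-yl acetate
Product: 6 (2E,6E)-9-hydroxy-3,7-dimethylnona-2,6-dien-1-yl acetate, via alkylborane 5 (not isolated)
Conditions: 9-BBN (1.1 equiv), THF, 0 °C to rt; then 30% H2O2, 3 M aq NaOAc, 0 °C to rt
Reagents that add atoms: hydrogen peroxide, OO
Why: Hydroboration–oxidation with 9-BBN takes place only at the monosubstituted terminal alkene of the diene with anti-Markovnikov regiochemistry, and the acetate-buffered peroxide oxidation spares the ester.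

Step 4
Reactants: 6 (2E,6E)-9-hydroxy-3,7-dimethylnona-2,6-dien-1-yl acetate
Product: 7 (2E,6E)-3,7-dimethyl-9-oxonona-2,6-dien-1-yl acetate
Conditions: Dess–Martin periodinane (1.2 equiv), NaHCO3, CH2Cl2, 0 °C; used crude
Reagents that add atoms: none
Why: Dess–Martin oxidation under bicarbonate buffering should give the β,γ-unsaturated aldehyde without migration of the C10=C1 alkene into conjugation.

Step 5
Reactants: 7 (2E,6E)-3,7-dimethyl-9-oxonona-2,6-dien-1-yl acetate; 8 tert-butyldimethyl(prop-2-yn-1-yloxy)silane
Product: 9 (2E,6E,9S)-12-[(tert-butyldimethylsilyl)oxy]-9-hydroxy-3,7-dimethyldodeca-2,6-dien-10-yn-1-yl acetate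
Conditions: 8 (2.8 equiv), Me2Zn (3 equiv), (R,R)-ProPhenol (20 mol%), Ph3P=O (40 mol%), toluene, 0 to 4 °C, slow addition of crude 7; aq NH4Cl work-up
Reagents that add atoms: none
Why: Catalytic asymmetric alkynylation of the aldehyde by the alkynylzinc under amine-free dinuclear zinc catalysis, the ligand being expected to deliver the alkynyl group to the Re face and so set C8 as S.

Step 6
Reactants: 9 (2E,6E,9S)-12-[(tert-butyldimethylsilyl)oxy]-9-hydroxy-3,7-dimethyldodeca-2,6-dien-10-yn-1-yl acetate
Product: 10 (2E,6E,9S)-12-[(tert-butyldimethylsilyl)oxy]-3,7-dimethyldodeca-2,6-dien-10-yne-1,9-diol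
Conditions: K2CO3 (0.3 equiv), MeOH, 0 °C
Reagents that add atoms: none
Why: Base-catalysed transesterification removes the primary acetate while the silyl ether and the propargylic carbinol are inert.

Step 7
Reactants: 10 (2E,6E,9S)-12-[(tert-butyldimethylsilyl)oxy]-3,7-dimethyldodeca-2,6-dien-10-yne-1,9-diol
Product: 11 (2E,6E,9S)-12-[(tert-butyldimethylsilyl)oxy]-9-hydroxy-3,7-dimethyldodeca-2,6-dien-10-ynal
Conditions: TEMPO (10 mol%), PhI(OAc)2 (1.1 equiv), CH2Cl2, rt
Reagents that add atoms: none
Why: The oxoammonium oxidation is strongly selective for the primary allylic alcohol over the hindered secondary propargylic alcohol and gives the E-enal without E/Z isomerisation.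

Step 8
Reactants: 11 (2E,6E,9S)-12-[(tert-butyldimethylsilyl)oxy]-9-hydroxy-3,7-dimethyldodeca-2,6-dien-10-ynal; 12 tiglic acid
Product: 13 (4S,6E,10E)-1-[(tert-butyldimethylsilyl)oxy]-6,10-dimethyl-12-oxododeca-6,10-dien-2-yn-4-yl (2E)-2-methylbut-2-enoate
Conditions: 12, 2,4,6-trichlorobenzoyl chloride, Et3N, toluene, rt; then 11, DMAP (cat.), rt
Reagents that add atoms: none
Why: Yamaguchi esterification acylates the secondary alcohol with retention at C8 and avoids the vinylketene pathway that would deconjugate the tiglate.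

Step 9
Reactants: 13 (4S,6E,10E)-1-[(tert-butyldimethylsilyl)oxy]-6,10-dimethyl-12-oxododeca-6,10-dien-2-yn-4-yl (2E)-2-methylbut-2-enoate
Product: 14 (4S,6E,10E)-1-hydroxy-6,10-dimethyl-12-oxododeca-6,10-dien-2-yn-4-yl (2E)-2-methylbut-2-enoate
Conditions: HF·pyridine, pyridine, THF, 0 °C
Reagents that add atoms: none
Why: Buffered fluoride desilylation cleaves the primary silyl ether and leaves the tiglate and the enal untouched.

Step 10
Reactants: 14 (4S,6E,10E)-1-hydroxy-6,10-dimethyl-12-oxododeca-6,10-dien-2-yn-4-yl (2E)-2-methylbut-2-enoate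
Product: 16 (4S,6E,10E)-1-bromo-6,10-dimethyl-12-oxododeca-6,10-dien-2-yn-4-yl (2E)-2-methylbut-2-enoate, via mesylate 15 (not isolated)
Conditions: MsCl, Et3N, CH2Cl2, −30 °C; then LiBr, THF, 0 °C to rt
Reagents that add atoms: lithium bromide, [Li+].[Br-]
Why: Mesylation followed by SN2 displacement with bromide gives the primary propargylic bromide under conditions that do not affect the enal, which a phosphine-based bromination would olefinate.

Step 11
Reactants: 16 (4S,6E,10E)-1-bromo-6,10-dimethyl-12-oxododeca-6,10-dien-2-yn-4-yl (2E)-2-methylbut-2-enoate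
Product: 17 (1S,3E,7E,9R)-10-ethenylidene-9-hydroxy-3,7-dimethylcyclodeca-3,7-dien-1-yl (2E)-2-methylbut-2-enoate (germacrane numbering: 6R,8S allenol with C7=C11=C13H2)
Conditions: CrCl2 (8 equiv), THF, rt, syringe-pump addition of 16 to a final 2 mM
Reagents that add atoms: none
Why: Nozaki–Hiyama–Kishi-type reaction in which divalent chromium converts the propargylic bromide into a propargylchromium species whose γ-carbon C7 adds to the aldehyde (SE2') to give the 2,3-allenol while closing the ten-membered ring, as in chromium-mediated allylation closures of germacranolide rings, with C6 set in a closed chromium-bridged transition state (O6 syn to C11) in which the E,E-chain is folded crown-like and the C8–O bond lies orthogonal to the reacting alkyne π-orbital, which should place O6 cis to the C8 tiglate.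

Step 12
Reactants: 17 (1S,3E,7E,9R)-10-ethenylidene-9-hydroxy-3,7-dimethylcyclodeca-3,7-dien-1-yl (2E)-2-methylbut-2-enoate
Product: 18 (6R,8S)-13-chloro-8-tigloyloxygermacra-1(10)E,4E,7(11)-trien-12,6-olide (butenolide fused at C6–C7, chloromethyl on C11)
Conditions: PdCl2 (10 mol%), CuCl2 (4 equiv), CO (1 atm), propylene oxide (5 equiv), THF, rt
Reagents that add atoms: carbon monoxide, [C-]#[O+]; CuCl2 (chlorine source), Cl[Cu]Cl
Why: PdCl2 and CO convert the C6 hydroxyl into an alkoxycarbonylpalladium species (O6–C12 bond), which inserts the allene by syn carbopalladation so that C12 bonds to the central carbon C11 and palladium becomes a π-allyl over C7–C11–C13; chloride transfer to the primary terminus C13, with CuCl2 as chloride source and reoxidant of the zerovalent palladium released, gives the conjugated butenolide. The closest known reaction type is the PdCl2/CuCl2 chlorocyclocarbonylation of 2,3-allenols to 3-chloromethyl-2(5H)-furanones, applied here to a macrocyclic secondary allenol. The butenolide ring closes by formation of the C12–C11 bond in a 5-exo migratory insertion onto the central allene carbon, the C11=C13 bond being exocyclic to the new ring and the C7=C11 bond retained inside it. No stereocentre is created: C6 and C8 are not touched, and the allene has no axial chirality because C13 is CH2. The step needs chloride delivery to C13 and not C7, secured by the fully substituted ring carbon C7 and by conjugation of the C7=C11 alkene with the new carbonyl, and chemoselectivity for the allenol over the two trisubstituted ring alkenes, secured by intramolecular delivery from the palladium alkoxide, by the CO atmosphere and by propylene oxide, which removes the HCl that would trigger transannular cyclisation.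

Step 13
Reactants: 18 (6R,8S)-13-chloro-8-tigloyloxygermacra-1(10)E,4E,7(11)-trien-12,6-olide
Product: 19 (1R,4R,5R,6S,8S,10R)-13-chloro-1,10:4,5-diepoxy-8-tigloyloxygermacr-7(11)-en-12,6-olide
Conditions: mCPBA (2.5 equiv), NaHCO3, CH2Cl2, 0 °C to rt
Reagents that add atoms: 3-chloroperoxybenzoic acid, OOC(=O)c1cccc(Cl)c1
Why: Prilezhaev epoxidation reaches only the two electron-rich trisubstituted ring alkenes (butenolide and tiglate alkenes are electron-poor), each on its exposed outer face in the crown conformer with both methyls syn and H6 eclipsing C15, which should give the 1R,10R and 4R,5R epoxides with the 4,5-epoxide threo to O6.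

Step 14
Reactants: 19 (1R,4R,5R,6S,8S,10R)-13-chloro-1,10:4,5-diepoxy-8-tigloyloxygermacr-7(11)-en-12,6-olide
Product: 21 (1R,4R,5R,6S,8S,10R)-1,10:4,5-diepoxy-13-hydroxy-8-tigloyloxygermacr-7(11)-en-12,6-olide (target CNP0111480.1), via formate ester 20 (not isolated)
Conditions: HCO2Na (3 equiv), DMF, rt to 40 °C; then MeOH, aq NaHCO3, 0 °C
Reagents that add atoms: sodium formate, [Na+].[O-]C=O
Why: SN2 displacement of the activated allylic chloride by formate (SN2' at the fully substituted C7 is blocked) followed by mild methanolysis of the labile formate should free the C13 hydroxyl while tiglate, lactone and epoxides survive.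

Compound list
1 | geranyl acetate, (2E)-3,7-dimethylocta-2,6-dien-1-yl acetate | CC(=O)OC/C=C(\C)CCC=C(C)C | starting material
2 | (2E,6E)-8-hydroxy-3,7-dimethylocta-2,6-dien-1-yl acetate | CC(=O)OC/C=C(\C)CC/C=C(\C)CO | intermediate
3 | (2E,6E)-3,7-dimethyl-8-oxoocta-2,6-dien-1-yl acetate | CC(=O)OC/C=C(\C)CC/C=C(\C)C=O | intermediate
4 | (2E,6E)-3,7-dimethylnona-2,6,8-trien-1-yl acetate | CC(=O)OC/C=C(\C)CC/C=C(\C)C=C | intermediate
5 | (2E,6E)-9-(9-borabicyclo[3.3.1]nonan-9-yl)-3,7-dimethylnona-2,6-dien-1-yl acetate | CC(=O)OC/C=C(\C)CC/C=C(\C)CCB1C2CCCC1CCC2 | intermediate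
6 | (2E,6E)-9-hydroxy-3,7-dimethylnona-2,6-dien-1-yl acetate | CC(=O)OC/C=C(\C)CC/C=C(\C)CCO | intermediate
7 | (2E,6E)-3,7-dimethyl-9-oxonona-2,6-dien-1-yl acetate | CC(=O)OC/C=C(\C)CC/C=C(\C)CC=O | intermediate
8 | tert-butyldimethyl(prop-2-yn-1-yloxy)silane | C#CCO[Si](C)(C)C(C)(C)C | starting material
9 | (2E,6E,9S)-12-[(tert-butyldimethylsilyl)oxy]-9-hydroxy-3,7-dimethyldodeca-2,6-dien-10-yn-1-yl acetate | CC(=O)OC/C=C(\C)CC/C=C(\C)C[C@H](O)C#CCO[Si](C)(C)C(C)(C)C | intermediate
10 | (2E,6E,9S)-12-[(tert-butyldimethylsilyl)oxy]-3,7-dimethyldodeca-2,6-dien-10-yne-1,9-diol | OC/C=C(\C)CC/C=C(\C)C[C@H](O)C#CCO[Si](C)(C)C(C)(C)C | intermediate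
11 | (2E,6E,9S)-12-[(tert-butyldimethylsilyl)oxy]-9-hydroxy-3,7-dimethyldodeca-2,6-dien-10-ynal | O=C/C=C(\C)CC/C=C(\C)C[C@H](O)C#CCO[Si](C)(C)C(C)(C)C | intermediate
12 | tiglic acid, (2E)-2-methylbut-2-enoic acid | C/C=C(\C)C(=O)O | starting material
13 | (4S,6E,10E)-1-[(tert-butyldimethylsilyl)oxy]-6,10-dimethyl-12-oxododeca-6,10-dien-2-yn-4-yl (2E)-2-methylbut-2-enoate | O=C/C=C(\C)CC/C=C(\C)C[C@H](OC(=O)/C(C)=C/C)C#CCO[Si](C)(C)C(C)(C)C | intermediate
14 | (4S,6E,10E)-1-hydroxy-6,10-dimethyl-12-oxododeca-6,10-dien-2-yn-4-yl (2E)-2-methylbut-2-enoate | O=C/C=C(\C)CC/C=C(\C)C[C@H](OC(=O)/C(C)=C/C)C#CCO | intermediate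
15 | (4S,6E,10E)-1-(methanesulfonyloxy)-6,10-dimethyl-12-oxododeca-6,10-dien-2-yn-4-yl (2E)-2-methylbut-2-enoate | O=C/C=C(\C)CC/C=C(\C)C[C@H](OC(=O)/C(C)=C/C)C#CCOS(C)(=O)=O | intermediate
16 | (4S,6E,10E)-1-bromo-6,10-dimethyl-12-oxododeca-6,10-dien-2-yn-4-yl (2E)-2-methylbut-2-enoate | O=C/C=C(\C)CC/C=C(\C)C[C@H](OC(=O)/C(C)=C/C)C#CCBr | intermediate
17 | (1S,3E,7E,9R)-10-ethenylidene-9-hydroxy-3,7-dimethylcyclodeca-3,7-dien-1-yl (2E)-2-methylbut-2-enoate (6R,8S macrocyclic allenol) | C=C=C1[C@H](O)/C=C(\C)CC/C=C(\C)C[C@@H]1OC(=O)/C(C)=C/C | intermediate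
18 | (6R,8S)-13-chloro-8-tigloyloxygermacra-1(10)E,4E,7(11)-trien-12,6-olide | C/C=C(\C)C(=O)O[C@H]1C/C(C)=C/CC/C(C)=C/[C@H]2OC(=O)C(CCl)=C12 | intermediate
19 | (1R,4R,5R,6S,8S,10R)-13-chloro-1,10:4,5-diepoxy-8-tigloyloxygermacr-7(11)-en-12,6-olide | C/C=C(\C)C(=O)O[C@H]1C[C@@]2(C)O[C@@H]2CC[C@@]2(C)O[C@@H]2[C@H]2OC(=O)C(CCl)=C12 | intermediate
20 | (1R,4R,5R,6S,8S,10R)-1,10:4,5-diepoxy-13-formyloxy-8-tigloyloxygermacr-7(11)-en-12,6-olide | C/C=C(\C)C(=O)O[C@H]1C[C@@]2(C)O[C@@H]2CC[C@@]2(C)O[C@@H]2[C@H]2OC(=O)C(COC=O)=C12 | intermediate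
21 | (1R,4R,5R,6S,8S,10R)-1,10:4,5-diepoxy-13-hydroxy-8-tigloyloxygermacr-7(11)-en-12,6-olide, CNP0111480.1 | C/C=C(\C)C(=O)O[C@H]1C[C@@]2(C)O[C@@H]2CC[C@@]2(C)O[C@@H]2[C@H]2OC(=O)C(CO)=C12 | target

Total step count: 14. Longest linear sequence: 14 steps, from geranyl acetate 1.

Steps most likely to fail

Step 12 (key step). What may go wrong: the electrophilic divalent palladium, or traces of HCl, engages the ring 1,5-diene in a Cope-type or transannular cyclisation, or zerovalent palladium ionises the allenylic tiglate, before the alkoxycarbonyl insertion takes place. Fallback: the order of epoxidation and carbonylation is reversed, so that no nucleophilic ring alkene is present when palladium is introduced. Setting out from 17, mCPBA (2.2 equiv, NaHCO3, CH2Cl2, 0 °C) epoxidises both ring alkenes, the free C6 hydroxyl delivering the peracid to the 4,5-alkene on the face syn to O6, to give the diepoxy allenol F1. F1 is then carbonylated under copper-free conditions (PdCl2(MeCN)2 cat., p-benzoquinone as terminal oxidant, LiCl as chloride source, CO 1 atm, THF, rt). This closes the same C12–C11 bond and returns to the route at 19.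

Step 11. What may go wrong: attack on the wrong aldehyde face (6,8-trans allenol), closure through C13 to the twelve-membered homopropargylic cycloalkyne, or oligomerisation at a practical concentration. Fallback for the stereochemical failure: the C6 centre is corrected by substitution and is no longer set during C–C bond formation. Setting out from 16, the same closure is accepted with the 6-epimeric allenol F2 as main product. Mitsunobu inversion (4-nitrobenzoic acid, PPh3, DIAD, THF, 0 °C) gives the 4-nitrobenzoate F3 with the required C6 configuration. Brief methanolysis (K2CO3, MeOH, 0 °C), which cleaves the activated nitrobenzoate before the hindered conjugated tiglate, returns to the route at 17.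

Step 5. What may go wrong: migration of the skipped C10=C1 alkene of 7 into conjugation or self-aldol under the zinc alkynylide conditions, and insufficient face selectivity with an unbranched aldehyde. Fallback: the carbinol configuration is set by reduction and not by addition. Setting out from 7, the lithium acetylide of 8 (n-BuLi, THF, −78 °C) gives the racemic propargylic alcohol F4. Dess–Martin oxidation gives the ynone F5. Midland reduction with (S)-Alpine-Borane (neat, rt), a neutral reagent that does not enolise the skipped ynone, returns to the route at 9.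

Further compounds
F1 | step 12 | (1R,4R,5R,6S,8S,10R)-1,10:4,5-diepoxy macrocyclic allenol (C7=C11=C13H2, C6 hydroxyl, C8 tiglate) | C/C=C(\C)C(=O)O[C@H]1C[C@@]2(C)O[C@@H]2CC[C@@]2(C)O[C@@H]2[C@@H](O)C1=C=C
F2 | step 11 | (1S,3E,7E,9S)-10-ethenylidene-9-hydroxy-3,7-dimethylcyclodeca-3,7-dien-1-yl (2E)-2-methylbut-2-enoate (6-epimer of 17) | C=C=C1[C@@H](O)/C=C(\C)CC/C=C(\C)C[C@@H]1OC(=O)/C(C)=C/C
F3 | step 11 | 4-nitrobenzoate of 17 at O6 | C=C=C1[C@H](OC(=O)c2ccc(cc2)[N+](=O)[O-])/C=C(\C)CC/C=C(\C)C[C@@H]1OC(=O)/C(C)=C/C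
F4 | step 5 | (2E,6E)-12-[(tert-butyldimethylsilyl)oxy]-9-hydroxy-3,7-dimethyldodeca-2,6-dien-10-yn-1-yl acetate, racemic at C9 | CC(=O)OC/C=C(\C)CC/C=C(\C)CC(O)C#CCO[Si](C)(C)C(C)(C)C
F5 | step 5 | (2E,6E)-12-[(tert-butyldimethylsilyl)oxy]-3,7-dimethyl-9-oxododeca-2,6-dien-10-yn-1-yl acetate | CC(=O)OC/C=C(\C)CC/C=C(\C)CC(=O)C#CCO[Si](C)(C)C(C)(C)C
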